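**Abbreviations:** MOM = methoxymethyl, TBS = tert-butyldimethylsilyl, TMS = trimethylsilyl, TES = triethylsilyl, prenyl = 3-methylbut-2-en-1-yl, DMDO = dimethyldioxirane, TMP = 2,2,6,6-tetramethylpiperidide.

## Structural features

The target is a flavonol: a 4H-chromen-4-one in which benzo ring A (C4a to C8a) is fused to pyranone ring C (O1, C2, C3, C4), and ring C carries phenyl ring B through the C2–C1' bond. Ring A holds a free catechol at C6/C7, ring C an enolic hydroxyl at C3 next to the C4 carbonyl, and ring B a second catechol unit in which O3' is a prenyl ether and O4' is free. There is no stereocentre, so the problem is one of regiochemistry and functional-group tolerance only. The aryl prenyl ether is the fragile group: it ionises to an allyl cation with protic or Lewis acids, rearranges on strong heating, and its trisubstituted alkene rules out hydrogenolysis late in the route. The free polyphenol (catechol plus 3-hydroxypyranone) also oxidises in air under base. The real difficulty is ring B, where two neighbouring phenols of nearly equal reactivity must end up differently substituted, and the end game, where the other oxygens must be unmasked without loss of the prenyl group. The key step exploits the fact that C2'–C3'–C4'–C5' with O3' and O4' map onto a 2,3-dioxygenated butadiene and C1'/C6' onto an alkyne on C2 of ring C, so O3' and O4' enter as two different enol ethers and no catechol is ever differentiated. The C4 carbonyl, relayed through C2=C3, polarises that alkyne and decides which diene terminus bonds to which alkyne carbon.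

## Logic of the disconnections

**23 to 21.** One O–Si bond and three O–CH2 acetal bonds are cut. The four hydroxyls must stay masked up to here because free phenols would protonate and destroy 19 in the ring-forming step. The gain is that everything after the key step is one deprotection flask. The demand is that acetal cleavage must not ionise the allylic aryl ether. The acetals are therefore exchanged for silyl groups under buffered, aprotic conditions (through 22), and all silyl ethers are then removed together with buffered fluoride.

**21 to 13 and 19.** The bonds C1'–C2' and C5'–C6' are cut, which removes ring B as a whole. This is the most simplifying cut because the unsymmetrical catechol becomes two enol ethers whose positions are fixed when 19 is made. The forward step needs the correct regiochemistry, attack on the alkyne and not on C2=C3, a temperature below that of sigmatropic rearrangement of 19, and clean loss of the amine from adduct 20.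

**13 to 12 to 10 and 11.** The C2–C(alkyne) bond is cut. C2 of the chromone behaves as the β-carbon of an enone, so a halide there couples readily and 11 supplies both alkyne carbons. The demand is that the terminal alkyne, once freed, is a conjugate acceptor, so the silyl group must come off under buffered, non-nucleophilic conditions.

**10 to 8.** The C2–I bond is cut. C2–H is the only C–H on ring C, it is acidified by O1, and it is flanked by the coordinating acetal oxygen on C3. Deprotonative metalation (through 9) followed by an iodine electrophile should therefore be regioselective. The base must metalate without adding to C2 or opening the pyranone.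

**8 to 7 to 5.** The C3–O bond is cut. Oxygen is placed on C3 by epoxidation of C2=C3 and isomerisation of epoxide 6, which needs no pre-oxygenated ketone. The demand is a neutral oxidant and only catalytic acid, because two aryl acetals are already present.

**5 to 2 and 3, and 2 to 1.** O1–C2 and C2–C3 are cut, so that C2 comes from the one-carbon unit 3 through enaminone 4. Compound 2 goes back to 1 by cutting two acetal C–O bonds. The forward protection must leave the chelated ortho hydroxyl free, since it becomes O1.

**19 to 18 to 17 and 3.** The O–Si bond is cut first, and then the C1=C2 bond of the diene, whose amino-bearing carbon comes from 3. The condensation must take place at the oxygen-bearing methylene of 17 and not at its methyl group, and no step may be hot enough to rearrange the prenyl vinyl ether.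

**17 to 16 to 14 and 15.** The C–CH3 bond and the ether C–O bond are cut. Alkylating an alkoxide with an α-halo ketone was set aside because such ketones enolise and self-condense under base. An α-chloro amide alkylates cleanly, and the N-methoxy-N-methylamide then stops at the ketone. This costs one step more than the shortest conceivable access and buys reliability.

## Other disconnections considered

**Alternative 1:** The cut runs through ring C at O1–C8a, C4–C4a and O1–C2. Ring A would come as a symmetric 4,5-dioxygenated aryne released from silyl triflate A1, and C2, C3, C4 with ring B as the α-oxygenated acrylic acid A2. In the forward step fluoride unmasks the aryne and the carboxylate oxygen adds to it. The aryl anion then attacks the acyl carbon (net insertion into the acyl C–O bond), and the ortho-acyl phenoxide closes by oxa-Michael addition to give flavanone A3 as a diastereomer mixture.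
- In its favour: the aryne is symmetric, so ring A poses no regiochemical question. Three bonds of ring C form in one operation. Aryne insertion into carboxylic acids is an established reaction class, so on precedent this step stands above the chosen one.
- Against it here: plain O-arylation of the acid (proton transfer to the aryl anion) competes with acyl migration. A3 is one oxidation level too low and carries a benzyl ether on O3', so dehydrogenation, hydrogenolysis, prenylation of the freed phenol and acetal removal next to the new prenyl ether would all have to follow. The two ring B oxygens of A2 must be told apart by classical selective protection, which is exactly what the chosen plan avoids. A1 needs a multi-step preparation.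
- Comparison: in convergence the two plans are equal, since both join a ring A piece and a ring B piece late. Mechanistically Alternative 1 has the safer ring formation. In step economy after the key step it is clearly longer, about four operations against one.

**Alternative 2:** The cut takes out C3 as a one-carbon unit by breaking C3–C4 and C2=C3. Ring A would be a salicylic acid whose phenol is acylated by the ring B benzoic acid and whose carboxyl group is a silyl ester (diester A4). C3 and its oxygen would come from the alkoxymethylene ylide A5. In the forward step A5 is acylated by the silyl ester and a second equivalent deprotonates the phosphonium salt. The acyl ylide then olefinates the neighbouring aryl ester carbonyl (intramolecular Wittig reaction), which closes ring C and gives the 3-alkoxyflavone A6 at the correct oxidation level.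
- In its favour: ring closure of such silyl esters with ylides to chromones and flavones is known chemistry. No oxidation-level change is needed. Both halves are simple benzoic acids.
- Against it here: an α-alkoxy acyl ylide is more hindered and less nucleophilic than the parent, and ester olefination is already demanding. Two equivalents of A5 are consumed. The ring B pattern must again come from selective protection and prenylation of a 3,4-dihydroxybenzoate. The prenyl ether then travels through more steps and must survive cleavage of a 2-(trimethylsilyl)ethyl ether and of three acetals.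
- Comparison: on step count Alternative 2 is the equal of the chosen plan and probably the better, and on precedent it is the better. The chosen plan is stronger on one structural point: its ring B pattern arises from orbital-controlled bond formation and not from a small acidity difference between two phenols. It also has the lighter deprotection burden.

**Alternative 3:** The cut is the single bond C4–C4a. The precursor is the bromo ester A7, an aryl ether that would be assembled by opening an aryl glycidate with a bromophenol at the benzylic carbon and silylating the new hydroxyl. In the forward step halogen–lithium exchange at C4a gives an aryllithium that attacks the methyl ester in a six-membered ring-forming acylation (Parham cyclisation) to give the 3-siloxyflavanone A8.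
- In its favour: the whole carbon skeleton and the C3 oxygen are in place before ring closure. The position of bromine fixes the ring A regiochemistry, which makes it the equal of the chosen plan on that point. Parham cycloacylation is well precedented.
- Against it here: the ester α-proton is acidic and the β-aryloxy group can leave, so elimination to a cinnamate competes with acylation. The epoxide opening must be regioselective with a hindered phenol. A8 is at the flavanonol oxidation level, so dehydrogenation, desilylation and acetal cleavage next to the prenyl ether must follow. Ring B still needs classical differentiation.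
- Comparison: the mechanism is better known than that of the chosen key step. The route is longer, and it is less tolerant at its key step (an alkyllithium against a near-neutral cycloaddition).

Key step: step 12

Assumption: the enolic 3-O-methoxymethyl ether on ring C is taken to respond to silyl triflate/2,2'-bipyridyl like the aryl methoxymethyl ethers on ring A (exchange to a silyl ether).

Check of structures: 13, 19 and 21 were compared atom by atom with 23. Connectivity and the (1Z) geometry of 19 (amino group trans to C3, the geometry able to react) are consistent, so no structure needed correction. The changes concern the access to 17, the telescoping on the way to 13, and the aprotic removal of the acetals.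

## Route

Step 1
Reactants: 1 1-(2,4,5-trihydroxyphenyl)ethan-1-one (2',4',5'-trihydroxyacetophenone)
Product: 2 1-[2-hydroxy-4,5-bis(methoxymethoxy)phenyl]ethan-1-one
Conditions: MOMCl (2.2 equiv), iPr2NEt, CH2Cl2, 0 °C to rt, Ar
Reagents that add atoms: chloromethyl methyl ether, COCCl
Why: O-alkylation of the two free phenols as acetals; the 2'-hydroxyl is hydrogen-bonded to the ketone and far less nucleophilic, so it should stay free for the later ring closure.

Step 2
Reactants: 2 1-[2-hydroxy-4,5-bis(methoxymethoxy)phenyl]ethan-1-one; 3 N,N-dimethylformamide dimethyl acetal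
Product: 5 6,7-bis(methoxymethoxy)-4H-chromen-4-one, via enaminone 4 (not isolated)
Conditions: 3 (neat), 90 °C; evaporate; AcOH, 70 °C
Reagents that add atoms: none
Why: Aminomethylenation of the methyl ketone gives the enaminone, and acid-promoted intramolecular oxa-Michael addition of the phenol with loss of Me2NH closes the pyranone (enaminone route to chromones); acetic acid is too weak to cleave aryl methoxymethyl ethers.

Step 3
Reactants: 5 6,7-bis(methoxymethoxy)-4H-chromen-4-one
Product: 7 3-hydroxy-6,7-bis(methoxymethoxy)-4H-chromen-4-one, via 2,3-epoxychromanone 6 (not isolated)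
Conditions: DMDO, acetone–CH2Cl2, 0 °C to rt; then TsOH·H2O (cat.), CH2Cl2, rt
Reagents that add atoms: dimethyldioxirane, CC1(C)OO1
Why: Epoxidation of C2=C3 by the neutral dioxirane, then acid-catalysed opening at the acetal carbon C2 and loss of H3 gives the 3-hydroxychromone (the dioxirane route to flavonols applied to a 2-unsubstituted chromone); the epoxide is racemic and both of its centres vanish.

Step 4
Reactants: 7 3-hydroxy-6,7-bis(methoxymethoxy)-4H-chromen-4-one
Product: 8 3,6,7-tris(methoxymethoxy)-4H-chromen-4-one
Conditions: MOMCl, iPr2NEt, CH2Cl2, 0 °C to rt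
Reagents that add atoms: chloromethyl methyl ether, COCCl
Why: O-alkylation of the acidic enolic 3-hydroxyl; the new acetal oxygen also serves as a coordinating group for the metalation that follows.

Step 5
Reactants: 8 3,6,7-tris(methoxymethoxy)-4H-chromen-4-one
Product: 10 2-iodo-3,6,7-tris(methoxymethoxy)-4H-chromen-4-one, via 2-chromonylzinc chloride 9 (not isolated)
Conditions: TMPZnCl·LiCl (1.2 equiv), THF, 25 °C; then I2, THF, 0 °C
Reagents that add atoms: iodine, II
Why: Directed deprotonative zincation: C2–H is the only C–H on ring C, acidified by O1 and flanked by the 3-acetal, and this mild zinc amide metalates chromones at C2 without adding to the enone or opening the ring; iodinolysis of the C–Zn bond gives the iodide.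

Step 6
Reactants: 10 2-iodo-3,6,7-tris(methoxymethoxy)-4H-chromen-4-one; 11 ethynyltrimethylsilane
Product: 12 3,6,7-tris(methoxymethoxy)-2-[(trimethylsilyl)ethynyl]-4H-chromen-4-one
Conditions: PdCl2(PPh3)2 (3 mol %), CuI (5 mol %), Et3N, THF, rt
Reagents that add atoms: none
Why: Sonogashira coupling; the C2–I bond of this β-iodo enone-type system should add oxidatively to zerovalent palladium (formed in situ) at room temperature, and acetals are inert to the conditions.

Step 7
Reactants: 12 3,6,7-tris(methoxymethoxy)-2-[(trimethylsilyl)ethynyl]-4H-chromen-4-one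
Product: 13 2-ethynyl-3,6,7-tris(methoxymethoxy)-4H-chromen-4-one
Conditions: Bu4NF, AcOH, THF, −20 °C
Reagents that add atoms: none
Why: Fluoride-induced protodesilylation of the alkynylsilane; buffering with acetic acid keeps alkoxide and hydroxide away from the conjugate-acceptor alkyne, and the acetals do not react with fluoride.

Step 8
Reactants: 14 3-methylbut-2-en-1-ol (prenol); 15 2-chloro-N-methoxy-N-methylacetamide
Product: 16 N-methoxy-N-methyl-2-[(3-methylbut-2-en-1-yl)oxy]acetamide
Conditions: NaH, THF, 0 °C; then 15, 0 °C to rt
Reagents that add atoms: none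
Why: Williamson ether synthesis on an α-chloro amide, a fast SN2 electrophile that, unlike an α-chloro ketone, should not enolise or self-condense under alkoxide.

Step 9
Reactants: 16 N-methoxy-N-methyl-2-[(3-methylbut-2-en-1-yl)oxy]acetamide
Product: 17 1-[(3-methylbut-2-en-1-yl)oxy]propan-2-one
Conditions: MeMgBr, THF, 0 °C; aq. NH4Cl
Reagents that add atoms: methylmagnesium bromide, C[Mg]Br
Why: Ketone synthesis from an N-methoxy-N-methylamide; the chelated tetrahedral intermediate persists until work-up, so addition should stop at the methyl ketone.

Step 10
Reactants: 17 1-[(3-methylbut-2-en-1-yl)oxy]propan-2-one; 3 N,N-dimethylformamide dimethyl acetal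
Product: 18 (3Z)-4-(dimethylamino)-3-[(3-methylbut-2-en-1-yl)oxy]but-3-en-2-one
Conditions: 3 (1.5 equiv), PhMe, 80 °C
Reagents that add atoms: none
Why: Aminomethylenation at the more acidic oxygen-bearing methylene (activated by carbonyl and alkoxy group) gives the push–pull enaminone with the amino group trans to acetyl, its thermodynamic geometry; 80 °C is well below the temperature at which a prenyl vinyl ether rearranges.

Step 11
Reactants: 18 (3Z)-4-(dimethylamino)-3-[(3-methylbut-2-en-1-yl)oxy]but-3-en-2-one
Product: 19 (1Z)-3-[(tert-butyldimethylsilyl)oxy]-N,N-dimethyl-2-[(3-methylbut-2-en-1-yl)oxy]buta-1,3-dien-1-amine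
Conditions: KN(SiMe3)2, THF, −78 °C; TBSCl, −78 °C to rt; filter, use crude
Reagents that add atoms: tert-butyldimethylsilyl chloride, CC(C)(C)[Si](C)(C)Cl
Why: Kinetic deprotonation of the methyl group of the vinylogous amide (its only enolisable position) and O-silylation of the enolate, the standard entry to 1-amino-3-siloxy dienes; the C1=C2 geometry of 18 carries over, so the amino group points away from C3.

Step 12
Reactants: 13 2-ethynyl-3,6,7-tris(methoxymethoxy)-4H-chromen-4-one; 19 (1Z)-3-[(tert-butyldimethylsilyl)oxy]-N,N-dimethyl-2-[(3-methylbut-2-en-1-yl)oxy]buta-1,3-dien-1-amine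
Product: 21 2-{4-[(tert-butyldimethylsilyl)oxy]-3-[(3-methylbut-2-en-1-yl)oxy]phenyl}-3,6,7-tris(methoxymethoxy)-4H-chromen-4-one, via aminocyclohexadiene adduct 20 (not isolated)
Conditions: 19 (1.5 equiv), PhMe, 45 °C; then AcOH (2 equiv), rt
Reagents that add atoms: none
Why: Proposed new method: the CH2 terminus of 19, made nucleophilic by both the amino and the siloxy group, should bond to the terminal alkyne carbon of 13 (the δ-carbon of the C4=O/C2=C3/C≡C acceptor chain) while the amino-bearing carbon bonds to the inner alkyne carbon, in a concerted, asynchronous (4+2) cycloaddition that gives the racemic cyclohexa-1,4-diene 20; a stepwise Michael–Mannich path would end in the same ring. The closest known reaction type is the Diels–Alder addition of 1-amino-3-siloxy and 1-alkoxy-3-siloxy dienes to acetylenic ketones and esters followed by elimination to 4-oxygenated arenes; new here are the vinylogous (ynenone) activation of the alkyne and the extra 2-alkoxy group on the diene. Ring B closes by intermolecular (4+2) annulation, the bonds C1'–C2' and C5'–C6' forming on the two alkyne carbons. In 20 the C–N bond is doubly allylic and vinylogous to the silyl enol ether, so N-protonation by AcOH, loss of Me2NH and loss of the C5' proton should give the aryl silyl ether with the Si–O bond intact. No stereocentre is created in 21: the single CH–N centre of 20 is erased on aromatisation. The regiochemistry needed (siloxy carbon para, prenyloxy carbon meta to C1') follows from pairing the most nucleophilic diene terminus with the most electrophilic alkyne carbon. Chemoselectivity for the unhindered terminal alkyne over the tetrasubstituted, donor-substituted C2=C3 bond is expected on steric and electronic grounds, and at 45 °C the prenyl vinyl ether of 19 should not yet undergo [3,3] rearrangement, whose bond-forming carbon is the hindered CMe2 terminus. Running the cycloaddition to completion before the acid is added keeps the liberated amine from adding to unreacted 13.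

Step 13
Reactants: 21 2-{4-[(tert-butyldimethylsilyl)oxy]-3-[(3-methylbut-2-en-1-yl)oxy]phenyl}-3,6,7-tris(methoxymethoxy)-4H-chromen-4-one
Product: 23 3,6,7-trihydroxy-2-{4-hydroxy-3-[(3-methylbut-2-en-1-yl)oxy]phenyl}-4H-chromen-4-one (target), via tris(trimethylsilyl) ether 22 (not isolated)
Conditions: TMSOTf, 2,2'-bipyridyl, MeCN, 0 °C to rt; then Bu4NF, AcOH, THF, 0 °C, Ar
Reagents that add atoms: none
Why: Silyl triflate buffered by 2,2'-bipyridyl exchanges aryl methoxymethyl ethers for silyl ethers without free protic acid, so the allylic aryl ether should not ionise; buffered fluoride then cleaves the three O–SiMe3 bonds and the aryl O–TBS bond together, and the acetic acid keeps the air-sensitive polyphenol from standing as its phenolate.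

## Compound list

1 | 1-(2,4,5-trihydroxyphenyl)ethan-1-one | CC(=O)c1cc(O)c(O)cc1O | starting material
2 | 1-[2-hydroxy-4,5-bis(methoxymethoxy)phenyl]ethan-1-one | CC(=O)c1cc(OCOC)c(OCOC)cc1O | intermediate
3 | N,N-dimethylformamide dimethyl acetal | COC(OC)N(C)C | starting material
4 | (2E)-3-(dimethylamino)-1-[2-hydroxy-4,5-bis(methoxymethoxy)phenyl]prop-2-en-1-one | CN(C)/C=C/C(=O)c1cc(OCOC)c(OCOC)cc1O | intermediate
5 | 6,7-bis(methoxymethoxy)-4H-chromen-4-one | O=c1ccoc2cc(OCOC)c(OCOC)cc12 | intermediate
6 | 2,3-epoxy-6,7-bis(methoxymethoxy)chroman-4-one (racemic, cis-fused; one enantiomer drawn) | O=C1[C@H]2O[C@H]2Oc2cc(OCOC)c(OCOC)cc21 | intermediate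
7 | 3-hydroxy-6,7-bis(methoxymethoxy)-4H-chromen-4-one | O=c1c(O)coc2cc(OCOC)c(OCOC)cc12 | intermediate
8 | 3,6,7-tris(methoxymethoxy)-4H-chromen-4-one | COCOc1coc2cc(OCOC)c(OCOC)cc2c1=O | intermediate
9 | chloro[3,6,7-tris(methoxymethoxy)-4-oxo-4H-chromen-2-yl]zinc (LiCl complex) | COCOc1c([Zn]Cl)oc2cc(OCOC)c(OCOC)cc2c1=O | intermediate
10 | 2-iodo-3,6,7-tris(methoxymethoxy)-4H-chromen-4-one | COCOc1c(I)oc2cc(OCOC)c(OCOC)cc2c1=O | intermediate
11 | ethynyltrimethylsilane | C#C[Si](C)(C)C | starting material
12 | 3,6,7-tris(methoxymethoxy)-2-[(trimethylsilyl)ethynyl]-4H-chromen-4-one | COCOc1c(C#C[Si](C)(C)C)oc2cc(OCOC)c(OCOC)cc2c1=O | intermediate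
13 | 2-ethynyl-3,6,7-tris(methoxymethoxy)-4H-chromen-4-one | C#Cc1oc2cc(OCOC)c(OCOC)cc2c(=O)c1OCOC | intermediate
14 | 3-methylbut-2-en-1-ol (prenol) | CC(C)=CCO | starting material
15 | 2-chloro-N-methoxy-N-methylacetamide | CON(C)C(=O)CCl | starting material
16 | N-methoxy-N-methyl-2-[(3-methylbut-2-en-1-yl)oxy]acetamide | CON(C)C(=O)COCC=C(C)C | intermediate
17 | 1-[(3-methylbut-2-en-1-yl)oxy]propan-2-one | CC(=O)COCC=C(C)C | intermediate
18 | (3Z)-4-(dimethylamino)-3-[(3-methylbut-2-en-1-yl)oxy]but-3-en-2-one | CN(C)/C=C(\OCC=C(C)C)C(C)=O | intermediate
19 | (1Z)-3-[(tert-butyldimethylsilyl)oxy]-N,N-dimethyl-2-[(3-methylbut-2-en-1-yl)oxy]buta-1,3-dien-1-amine | CN(C)/C=C(\OCC=C(C)C)C(=C)O[Si](C)(C)C(C)(C)C | intermediate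
20 | 2-{4-[(tert-butyldimethylsilyl)oxy]-6-(dimethylamino)-5-[(3-methylbut-2-en-1-yl)oxy]cyclohexa-1,4-dien-1-yl}-3,6,7-tris(methoxymethoxy)-4H-chromen-4-one (racemic) | CN(C)C1C(OCC=C(C)C)=C(O[Si](C)(C)C(C)(C)C)CC=C1c1oc2cc(OCOC)c(OCOC)cc2c(=O)c1OCOC | intermediate
21 | 2-{4-[(tert-butyldimethylsilyl)oxy]-3-[(3-methylbut-2-en-1-yl)oxy]phenyl}-3,6,7-tris(methoxymethoxy)-4H-chromen-4-one | CC(C)=CCOc1cc(-c2oc3cc(OCOC)c(OCOC)cc3c(=O)c2OCOC)ccc1O[Si](C)(C)C(C)(C)C | intermediate
22 | 2-{4-[(tert-butyldimethylsilyl)oxy]-3-[(3-methylbut-2-en-1-yl)oxy]phenyl}-3,6,7-tris[(trimethylsilyl)oxy]-4H-chromen-4-one | CC(C)=CCOc1cc(-c2oc3cc(O[Si](C)(C)C)c(O[Si](C)(C)C)cc3c(=O)c2O[Si](C)(C)C)ccc1O[Si](C)(C)C(C)(C)C | intermediate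
23 | 3,6,7-trihydroxy-2-{4-hydroxy-3-[(3-methylbut-2-en-1-yl)oxy]phenyl}-4H-chromen-4-one | CC(C)=CCOc1cc(-c2oc3cc(O)c(O)cc3c(=O)c2O)ccc1O | target

## Step count and least certain steps

Total: 13 steps. Longest linear sequence: 9 steps (steps 1 to 7, then 12 and 13, from 1). The diene branch is 4 steps (steps 8 to 11).

**Step 12 (key step).** The most likely failure is insufficient reactivity of the alkyne. Its activation is relayed through C2=C3 and damped by the ring oxygen and the 3-alkoxy group, so the cycloaddition may be slower than hydrolysis or sigmatropic rearrangement of the diene. The amine set free early may also add to the remaining alkyne, and a Michael addition may stall without ring closure. The fallback gives up the benzannulation and uses known flavonol chemistry, starting from 2 and returning at 23.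
- 3,4-Dihydroxybenzaldehyde is protected at its more acidic 4-hydroxyl (MOMCl, K2CO3, acetone) to give 3-hydroxy-4-(methoxymethoxy)benzaldehyde F1.
- Prenyl bromide and K2CO3 in DMF convert F1 into 4-(methoxymethoxy)-3-[(3-methylbut-2-en-1-yl)oxy]benzaldehyde F2.
- Claisen–Schmidt condensation of 2 with F2 (KOH, EtOH) gives the chalcone (2E)-1-[2-hydroxy-4,5-bis(methoxymethoxy)phenyl]-3-{4-(methoxymethoxy)-3-[(3-methylbut-2-en-1-yl)oxy]phenyl}prop-2-en-1-one F3.
- Algar–Flynn–Oyamada oxidation (H2O2, NaOH, MeOH) passes through trans-3-hydroxy-6,7-bis(methoxymethoxy)-2-{4-(methoxymethoxy)-3-[(3-methylbut-2-en-1-yl)oxy]phenyl}chroman-4-one F4 (not isolated) to the flavonol 3-hydroxy-6,7-bis(methoxymethoxy)-2-{4-(methoxymethoxy)-3-[(3-methylbut-2-en-1-yl)oxy]phenyl}-4H-chromen-4-one F5.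
- The acetal exchange of step 13 then gives 2-{3-[(3-methylbut-2-en-1-yl)oxy]-4-[(trimethylsilyl)oxy]phenyl}-3,6,7-tris[(trimethylsilyl)oxy]-4H-chromen-4-one F6 (not isolated), and buffered fluoride gives 23.
- This detour pays for its safety with the selective protection of a catechol that the main route avoids.

**Step 13.** The risk is ionisation of the allylic aryl ether by the silyl triflate (loss or migration of the prenyl group) in competition with acetal exchange, and air oxidation of the polyphenol in the fluoride stage. The fallback moves the acetal cleavage in front of the cycloaddition, so that no prenyl ether is present when the acetals go. It sets out from 13 and returns at 23.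
- TESOTf and 2,2'-bipyridyl convert 13 directly into 2-ethynyl-3,6,7-tris[(triethylsilyl)oxy]-4H-chromen-4-one F7.
- Cycloaddition of F7 with 19 as in step 12 gives 2-{4-[(tert-butyldimethylsilyl)oxy]-6-(dimethylamino)-5-[(3-methylbut-2-en-1-yl)oxy]cyclohexa-1,4-dien-1-yl}-3,6,7-tris[(triethylsilyl)oxy]-4H-chromen-4-one F8 (not isolated).
- Loss of amine from F8 gives 2-{4-[(tert-butyldimethylsilyl)oxy]-3-[(3-methylbut-2-en-1-yl)oxy]phenyl}-3,6,7-tris[(triethylsilyl)oxy]-4H-chromen-4-one F9, and one treatment with Bu4NF/AcOH gives 23.

**Step 5.** The risk is metalation on ring A (C5 or C8, each ortho to an acetal oxygen) or incomplete zincation because the 3-alkoxy group lowers the acidity of C2–H. The fallback uses electrophilic instead of anionic chemistry. It sets out from 7 and returns at 10. The enolic 3-hydroxyl of 7 directs iodination to C2 (I2, NaHCO3, aqueous THF), as in 3-hydroxy-4-pyranones, to give 3-hydroxy-2-iodo-6,7-bis(methoxymethoxy)-4H-chromen-4-one F10. Acetalisation with MOMCl/iPr2NEt then gives 10.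

**Step 3.** The risk is slow epoxidation of the vinylogous ester double bond, with oxidation of acetal C–H bonds or hydrolytic opening of the epoxide taking over. The fallback introduces the C3 oxygen through a halide. It sets out from 2 and returns at 7.
- Enaminone 4, made as in step 2, is cyclised with I2 to 3-iodo-6,7-bis(methoxymethoxy)-4H-chromen-4-one F11.
- Miyaura borylation (B2pin2, PdCl2(dppf), KOAc, dioxane) gives 6,7-bis(methoxymethoxy)-3-(4,4,5,5-tetramethyl-1,3,2-dioxaborolan-2-yl)-4H-chromen-4-one F12.
- Oxidation with NaBO3·4H2O gives 7.

**Step 7.** The risk is conjugate addition of fluoride, acetate or adventitious hydroxide to the freed ynenone, or its oligomerisation during desilylation. The fallback avoids the silyl alkyne altogether: 10 is coupled with tributyl(ethynyl)stannane (Stille coupling, Pd(PPh3)4, PhMe, 60 °C) to give 13 directly. It sets out from 10, returns at 13, and makes no new compound (F0).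

## Further compounds

F1 | step 12 | 3-hydroxy-4-(methoxymethoxy)benzaldehyde | COCOc1ccc(C=O)cc1O
F2 | step 12 | 4-(methoxymethoxy)-3-[(3-methylbut-2-en-1-yl)oxy]benzaldehyde | COCOc1ccc(C=O)cc1OCC=C(C)C
F3 | step 12 | (2E)-1-[2-hydroxy-4,5-bis(methoxymethoxy)phenyl]-3-{4-(methoxymethoxy)-3-[(3-methylbut-2-en-1-yl)oxy]phenyl}prop-2-en-1-one | COCOc1ccc(/C=C/C(=O)c2cc(OCOC)c(OCOC)cc2O)cc1OCC=C(C)C
F4 | step 12 | trans-3-hydroxy-6,7-bis(methoxymethoxy)-2-{4-(methoxymethoxy)-3-[(3-methylbut-2-en-1-yl)oxy]phenyl}chroman-4-one (racemic, one enantiomer drawn, not isolated) | COCOc1ccc([C@@H]2[C@@H](O)C(=O)c3cc(OCOC)c(OCOC)cc3O2)cc1OCC=C(C)C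
F5 | step 12 | 3-hydroxy-6,7-bis(methoxymethoxy)-2-{4-(methoxymethoxy)-3-[(3-methylbut-2-en-1-yl)oxy]phenyl}-4H-chromen-4-one | COCOc1ccc(-c2oc3cc(OCOC)c(OCOC)cc3c(=O)c2O)cc1OCC=C(C)C
F6 | step 12 | 2-{3-[(3-methylbut-2-en-1-yl)oxy]-4-[(trimethylsilyl)oxy]phenyl}-3,6,7-tris[(trimethylsilyl)oxy]-4H-chromen-4-one (not isolated) | CC(C)=CCOc1cc(-c2oc3cc(O[Si](C)(C)C)c(O[Si](C)(C)C)cc3c(=O)c2O[Si](C)(C)C)ccc1O[Si](C)(C)C
F7 | step 13 | 2-ethynyl-3,6,7-tris[(triethylsilyl)oxy]-4H-chromen-4-one | C#Cc1oc2cc(O[Si](CC)(CC)CC)c(O[Si](CC)(CC)CC)cc2c(=O)c1O[Si](CC)(CC)CC
F8 | step 13 | 2-{4-[(tert-butyldimethylsilyl)oxy]-6-(dimethylamino)-5-[(3-methylbut-2-en-1-yl)oxy]cyclohexa-1,4-dien-1-yl}-3,6,7-tris[(triethylsilyl)oxy]-4H-chromen-4-one (racemic, not isolated) | CN(C)C1C(OCC=C(C)C)=C(O[Si](C)(C)C(C)(C)C)CC=C1c1oc2cc(O[Si](CC)(CC)CC)c(O[Si](CC)(CC)CC)cc2c(=O)c1O[Si](CC)(CC)CC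
F9 | step 13 | 2-{4-[(tert-butyldimethylsilyl)oxy]-3-[(3-methylbut-2-en-1-yl)oxy]phenyl}-3,6,7-tris[(triethylsilyl)oxy]-4H-chromen-4-one | CC(C)=CCOc1cc(-c2oc3cc(O[Si](CC)(CC)CC)c(O[Si](CC)(CC)CC)cc3c(=O)c2O[Si](CC)(CC)CC)ccc1O[Si](C)(C)C(C)(C)C
F10 | step 5 | 3-hydroxy-2-iodo-6,7-bis(methoxymethoxy)-4H-chromen-4-one | O=c1c(O)c(I)oc2cc(OCOC)c(OCOC)cc12
F11 | step 3 | 3-iodo-6,7-bis(methoxymethoxy)-4H-chromen-4-one | O=c1c(I)coc2cc(OCOC)c(OCOC)cc12
F12 | step 3 | 6,7-bis(methoxymethoxy)-3-(4,4,5,5-tetramethyl-1,3,2-dioxaborolan-2-yl)-4H-chromen-4-one | CC1(C)OB(c2coc3cc(OCOC)c(OCOC)cc3c2=O)OC1(C)C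
F0 | step 7 | none | none
A1 | alternative 1 | 4,5-bis(methoxymethoxy)-2-(trimethylsilyl)phenyl trifluoromethanesulfonate | COCOc1cc(OS(=O)(=O)C(F)(F)F)c([Si](C)(C)C)cc1OCOC
A2 | alternative 1 | (2Z)-3-[3-(benzyloxy)-4-(methoxymethoxy)phenyl]-2-(methoxymethoxy)prop-2-enoic acid | COCO/C(=C\c1ccc(OCOC)c(OCc2ccccc2)c1)C(=O)O
A3 | alternative 1 | 2-[3-(benzyloxy)-4-(methoxymethoxy)phenyl]-3,6,7-tris(methoxymethoxy)chroman-4-one (diastereomer mixture, both centres lost later) | O=C1c2cc(OCOC)c(OCOC)cc2OC(c2ccc(OCOC)c(OCc3ccccc3)c2)C1OCOC
A4 | alternative 2 | tert-butyldimethylsilyl 4,5-bis(methoxymethoxy)-2-({4-(methoxymethoxy)-3-[(3-methylbut-2-en-1-yl)oxy]benzoyl}oxy)benzoate | COCOc1cc(OC(=O)c2ccc(OCOC)c(OCC=C(C)C)c2)c(C(=O)O[Si](C)(C)C(C)(C)C)cc1OCOC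
A5 | alternative 2 | triphenyl{[2-(trimethylsilyl)ethoxy]methylidene}phosphorane | C[Si](C)(C)CCOC=P(c1ccccc1)(c1ccccc1)c1ccccc1
A6 | alternative 2 | 6,7-bis(methoxymethoxy)-2-{4-(methoxymethoxy)-3-[(3-methylbut-2-en-1-yl)oxy]phenyl}-3-[2-(trimethylsilyl)ethoxy]-4H-chromen-4-one | CC(C)=CCOc1cc(-c2oc3cc(OCOC)c(OCOC)cc3c(=O)c2OCC[Si](C)(C)C)ccc1OCOC
A7 | alternative 3 | methyl 3-[2-bromo-4,5-bis(methoxymethoxy)phenoxy]-2-[(tert-butyldimethylsilyl)oxy]-3-{4-(methoxymethoxy)-3-[(3-methylbut-2-en-1-yl)oxy]phenyl}propanoate (racemic, both centres lost later) | COC(=O)C(O[Si](C)(C)C(C)(C)C)C(Oc1cc(OCOC)c(OCOC)cc1Br)c1ccc(OCOC)c(OCC=C(C)C)c1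
A8 | alternative 3 | 3-[(tert-butyldimethylsilyl)oxy]-6,7-bis(methoxymethoxy)-2-{4-(methoxymethoxy)-3-[(3-methylbut-2-en-1-yl)oxy]phenyl}chroman-4-one (racemic, both centres lost later) | CC(C)(C)[Si](C)(C)OC1C(=O)c2cc(OCOC)c(OCOC)cc2OC1c1ccc(OCOC)c(OCC=C(C)C)c1
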